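**Plan**

1. Retrosynthesis: the O7–CH2 bond of a methoxymethyl ether is cut first; then the four bonds that build the pyranone (C8a–O1, C4a–C4, C3–C4, O1–C2) are cut together, giving a ring A aryne, DMF (C4) and an arylacetate (C2, C3 and the chroman).
2. Enabling feature: in the coumarin (O1, C2–C4, C4a, C5–C8, C8a) O1 and C4 sit on the adjacent ring carbons C8a and C4a, and the C5 methoxy group is next to C4a, so a C4a–C8a aryne polarised by that group can take up the C=O of DMF with O at C8a and C at C4a.
3. Forward, ring A: 5-methoxyresorcinol is brominated, bis-silylated, rearranged (retro-Brook) and triflated, then protected as the methoxymethyl ether (four steps to the ortho-silylaryl triflate).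
4. Forward, rings C and D: 2,4-dihydroxyacetophenone and 3-methylbut-2-enal close the dimethylpyran ring first; O-methylation, hydrogenation and an oxidative 1,2-aryl shift give the arylacetate (four steps).
5. The pyranone (ring B) closes last in the three-component annulation; mild acid then frees O7.
6. Stereochemistry: the target has no stereocentre; only regiochemistry has to be secured (bromination, chromene annulation, aryne addition).

Key step: step 9

Remark: the SMILES is taken as the full definition of the target (achiral). Ring A is the benzo ring of the coumarin, ring B the pyranone, ring C the benzo ring of the chroman, ring D the dihydropyran; chroman atoms are primed.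

**Route**

Step 1
Reactants: 1 5-methoxyresorcinol (5-methoxybenzene-1,3-diol)
Product: 2 4-bromo-5-methoxybenzene-1,3-diol
Conditions: NBS (1.0 equiv), MeCN, −30 → 0 °C
Reagents that add atoms: N-bromosuccinimide, O=C1CCC(=O)N1Br
Why: Electrophilic aromatic bromination under the para-selective NBS/acetonitrile conditions should go para to one hydroxyl (C4 or the equivalent C6) rather than between the two hydroxyls, as in the 4-bromination of resorcinol and orcinol, and one equivalent at low temperature limits dibromination.

Step 2
Reactants: 2 4-bromo-5-methoxybenzene-1,3-diol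
Product: 3 2-bromo-1-methoxy-3,5-bis(trimethylsilyloxy)benzene
Conditions: (Me3Si)2NH, THF, reflux; evaporation, used crude
Reagents that add atoms: hexamethyldisilazane, C[Si](C)(C)N[Si](C)(C)C
Why: Silylation of both phenols with hexamethyldisilazane releases only ammonia, so the moisture-sensitive bis-silyl ether can be taken on without purification.

Step 3
Reactants: 3 2-bromo-1-methoxy-3,5-bis(trimethylsilyloxy)benzene
Product: 7 5-hydroxy-3-methoxy-2-(trimethylsilyl)phenyl trifluoromethanesulfonate, via aryllithium 4 (not isolated), via lithium silylphenoxide 5 (not isolated), via silyl ether triflate 6 (not isolated)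
Conditions: n-BuLi (1.1 equiv), THF, −78 °C; Tf2O (1.1 equiv), −78 °C; then dilute aq. HCl, THF, 0 °C, 10 min
Reagents that add atoms: trifluoromethanesulfonic anhydride, O=S(=O)(OS(=O)(=O)C(F)(F)F)C(F)(F)F
Why: Bromine–lithium exchange gives aryllithium 4, whose neighbouring silyl ether undergoes the anionic 1,3 O-to-C silyl shift (retro-Brook rearrangement) to phenoxide 5, so only the oxygen next to the new C–Si bond is triflated (6), and the remote aryl silyl ether is then hydrolysed by the brief acidic work-up, which should be too mild for protodesilylation at carbon.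

Step 4
Reactants: 7 5-hydroxy-3-methoxy-2-(trimethylsilyl)phenyl trifluoromethanesulfonate
Product: 8 3-methoxy-5-(methoxymethoxy)-2-(trimethylsilyl)phenyl trifluoromethanesulfonate
Conditions: MOMCl, i-Pr2NEt, CH2Cl2, 0 °C → rt
Reagents that add atoms: chloromethyl methyl ether, COCCl
Why: Amine-mediated O-alkylation of the phenol to the methoxymethyl acetal should leave the silyl triflate untouched, since no fluoride or alkoxide is present and the phenol is para, not ortho, to silicon.

Step 5
Reactants: 9 2,4-dihydroxyacetophenone; 10 3-methylbut-2-enal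
Product: 12 1-(5-hydroxy-2,2-dimethyl-2H-chromen-6-yl)ethan-1-one, via dienone 11 (not isolated)
Conditions: ethylenediammonium diacetate (10 mol%), xylene, 140 °C
Reagents that add atoms: none
Why: Amine-catalysed Knoevenagel-type condensation of the enal at C3 of the resorcinol ring gives dienone 11, which closes ring D by oxa-6π electrocyclisation; the 2-hydroxyl is hydrogen-bonded to the acetyl group, so closure goes through the 4-oxygen and the angular 5-hydroxychromene should result.

Step 6
Reactants: 12 1-(5-hydroxy-2,2-dimethyl-2H-chromen-6-yl)ethan-1-one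
Product: 13 1-(5-methoxy-2,2-dimethyl-2H-chromen-6-yl)ethan-1-one
Conditions: MeI, K2CO3, acetone, reflux
Reagents that add atoms: iodomethane, CI
Why: Williamson O-methylation of the hydrogen-bonded phenol with iodomethane and K2CO3 is a standard operation on 5-hydroxy-6-acylchromenes.

Step 7
Reactants: 13 1-(5-methoxy-2,2-dimethyl-2H-chromen-6-yl)ethan-1-one
Product: 14 1-(5-methoxy-2,2-dimethylchroman-6-yl)ethan-1-one
Conditions: H2 (1 atm), 10% Pd/C, EtOAc, rt
Reagents that add atoms: none
Why: Heterogeneous catalytic hydrogenation saturates the styrenic C3'–C4' bond of ring D while the aryl ketone, deactivated by the ortho and para oxygens, should survive at one atmosphere; it is done here because the next oxidant would attack the chromene alkene.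

Step 8
Reactants: 14 1-(5-methoxy-2,2-dimethylchroman-6-yl)ethan-1-one
Product: 15 methyl 2-(5-methoxy-2,2-dimethylchroman-6-yl)acetate
Conditions: Tl(NO3)3·3H2O (1.1 equiv), MeOH/HC(OMe)3 (1:1), rt
Reagents that add atoms: methanol, CO (trimethyl orthoformate, COC(OC)OC, is an equivalent source of the same methoxy group)
Why: Thallium trinitrate-mediated oxidative rearrangement of an aryl methyl ketone: α-oxythallation is followed by 1,2-shift of the electron-rich 2,4-dioxygenated aryl group with loss of monovalent thallium, which gives the methyl arylacetate directly, as is well established for alkoxyacetophenones.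

Step 9
Reactants: 8 3-methoxy-5-(methoxymethoxy)-2-(trimethylsilyl)phenyl trifluoromethanesulfonate; 15 methyl 2-(5-methoxy-2,2-dimethylchroman-6-yl)acetate; 16 N,N-dimethylformamide
Product: 23 5-methoxy-7-(methoxymethoxy)-3-(5-methoxy-2,2-dimethylchroman-6-yl)-2H-chromen-2-one, via sodium ester enolate 17 (not isolated), via aryne 18 (not isolated), via benzoxete 19 (not isolated), via quinone methide 20 (not isolated), via Mannich adduct 21 (not isolated), via aminodihydrocoumarin 22 (not isolated)
Conditions: flask 1: 15, NaN(SiMe3)2 (1.05 equiv), THF, −78 °C; flask 2: 8 (1.5 equiv), anhydrous Bu4NF (3 equiv), DMF 16 as solvent, 0 °C → rt, 10 min; flask 1 into flask 2 at −40 °C → rt, then 50 °C; aq. NH4Cl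
Reagents that add atoms: none
Why: Fluoride attacks silicon in 8 and expels triflate to give aryne 18; in DMF as solvent the formamide oxygen adds to the aryne carbon meta to the methoxy group (future C8a) and the aryl anion that develops beside the methoxy group (future C4a) closes on the iminium carbon, a formal [2+2] closure of the four-membered ring of benzoxete 19, which opens electrocyclically to the dimethylaminomethylene ortho-quinone methide 20. Enolate 17, added only after the aryne has been consumed, attacks the exocyclic carbon of 20 in a Mannich-type conjugate addition (C3–C4) to give phenoxide 21, whose oxygen closes ring B by 6-exo-trig acyl substitution at the ester with loss of methoxide (O1–C2) to give 22, and E1cB loss of dimethylamine across C3–C4 then gives the aromatic pyranone of 23. The closest known reaction type is the three-component coupling of arynes, DMF and active methylene compounds or ester enolates to coumarins through insertion of the aryne into the formamide C=O bond. No stereocentre reaches the product, since the two sp3 centres of 21 and 22, formed without control, are erased by the elimination. The step needs regioselective addition across the unsymmetrical aryne, secured by the C5 methoxy group, whose inductive pull and the resulting aryne distortion make the distal carbon the electrophilic one and place the carbanion ortho to oxygen, while the C7 acetal is meta and para to the two aryne carbons and should have almost no influence. It also needs capture of the aryne by DMF rather than by the enolate, secured by DMF as solvent, a soluble fluoride source for fast aryne generation and the sequential addition.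

Step 10
Reactants: 23 5-methoxy-7-(methoxymethoxy)-3-(5-methoxy-2,2-dimethylchroman-6-yl)-2H-chromen-2-one
Product: 24 7-hydroxy-5-methoxy-3-(5-methoxy-2,2-dimethylchroman-6-yl)-2H-chromen-2-one (CNP0139207.0)
Conditions: 3 M aq. HCl, MeOH/THF, 50 °C
Reagents that add atoms: none
Why: Acid-catalysed solvolysis of the methoxymethyl acetal through an oxocarbenium ion should free O7, while the aryl methyl ethers, the coumarin lactone and the 2,2-dimethylchroman ether (itself the product of acid cyclisation of prenylphenols) are stable to dilute HCl in methanol.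

**Compound list**

1 | 5-methoxyresorcinol (5-methoxybenzene-1,3-diol) | COc1cc(O)cc(O)c1 | starting material
2 | 4-bromo-5-methoxybenzene-1,3-diol | COc1cc(O)cc(O)c1Br | intermediate
3 | 2-bromo-1-methoxy-3,5-bis(trimethylsilyloxy)benzene | COc1cc(O[Si](C)(C)C)cc(O[Si](C)(C)C)c1Br | intermediate
4 | [2-methoxy-4,6-bis(trimethylsilyloxy)phenyl]lithium | COc1cc(O[Si](C)(C)C)cc(O[Si](C)(C)C)c1[Li] | intermediate
5 | lithium 3-methoxy-2-(trimethylsilyl)-5-(trimethylsilyloxy)phenoxide | COc1cc(O[Si](C)(C)C)cc([O-])c1[Si](C)(C)C.[Li+] | intermediate
6 | 3-methoxy-2-(trimethylsilyl)-5-(trimethylsilyloxy)phenyl trifluoromethanesulfonate | COc1cc(O[Si](C)(C)C)cc(OS(=O)(=O)C(F)(F)F)c1[Si](C)(C)C | intermediate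
7 | 5-hydroxy-3-methoxy-2-(trimethylsilyl)phenyl trifluoromethanesulfonate | COc1cc(O)cc(OS(=O)(=O)C(F)(F)F)c1[Si](C)(C)C | intermediate
8 | 3-methoxy-5-(methoxymethoxy)-2-(trimethylsilyl)phenyl trifluoromethanesulfonate | COCOc1cc(OC)c([Si](C)(C)C)c(OS(=O)(=O)C(F)(F)F)c1 | intermediate
9 | 2,4-dihydroxyacetophenone | CC(=O)c1ccc(O)cc1O | starting material
10 | 3-methylbut-2-enal | CC(C)=CC=O | starting material
11 | 4-acetyl-3-hydroxy-2-(3-methylbut-2-en-1-ylidene)cyclohexa-3,5-dien-1-one | CC(=O)C1=C(O)C(=CC=C(C)C)C(=O)C=C1 | intermediate
12 | 1-(5-hydroxy-2,2-dimethyl-2H-chromen-6-yl)ethan-1-one | CC(=O)c1ccc2OC(C)(C)C=Cc2c1O | intermediate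
13 | 1-(5-methoxy-2,2-dimethyl-2H-chromen-6-yl)ethan-1-one | CC(=O)c1ccc2OC(C)(C)C=Cc2c1OC | intermediate
14 | 1-(5-methoxy-2,2-dimethylchroman-6-yl)ethan-1-one | CC(=O)c1ccc2OC(C)(C)CCc2c1OC | intermediate
15 | methyl 2-(5-methoxy-2,2-dimethylchroman-6-yl)acetate | COC(=O)Cc1ccc2OC(C)(C)CCc2c1OC | intermediate
16 | N,N-dimethylformamide | CN(C)C=O | starting material
17 | sodium 1-methoxy-2-(5-methoxy-2,2-dimethylchroman-6-yl)ethen-1-olate | COC([O-])=Cc1ccc2OC(C)(C)CCc2c1OC.[Na+] | intermediate
18 | 3-methoxy-5-(methoxymethoxy)benzyne (1,2-didehydro-3-methoxy-5-(methoxymethoxy)benzene) | COCOC1=CC#CC(OC)=C1 | intermediate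
19 | 3-methoxy-5-(methoxymethoxy)-N,N-dimethyl-2H-benzo[b]oxet-2-amine (racemic) | CN(C)C1Oc2cc(OCOC)cc(OC)c12 | intermediate
20 | 6-[(dimethylamino)methylidene]-5-methoxy-3-(methoxymethoxy)cyclohexa-2,4-dien-1-one | CN(C)C=C1C(=O)C=C(OCOC)C=C1OC | intermediate
21 | sodium 2-[1-(dimethylamino)-3-methoxy-2-(5-methoxy-2,2-dimethylchroman-6-yl)-3-oxopropyl]-3-methoxy-5-(methoxymethoxy)phenoxide (mixture of diastereomers) | COC(=O)C(c1ccc2OC(C)(C)CCc2c1OC)C(N(C)C)c1c([O-])cc(OCOC)cc1OC.[Na+] | intermediate
22 | 4-(dimethylamino)-5-methoxy-7-(methoxymethoxy)-3-(5-methoxy-2,2-dimethylchroman-6-yl)chroman-2-one (mixture of diastereomers) | COCOc1cc(OC)c2C(N(C)C)C(c3ccc4OC(C)(C)CCc4c3OC)C(=O)Oc2c1 | intermediate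
23 | 5-methoxy-7-(methoxymethoxy)-3-(5-methoxy-2,2-dimethylchroman-6-yl)-2H-chromen-2-one | COCOc1cc(OC)c2cc(-c3ccc4OC(C)(C)CCc4c3OC)c(=O)oc2c1 | intermediate
24 | 7-hydroxy-5-methoxy-3-(5-methoxy-2,2-dimethylchroman-6-yl)-2H-chromen-2-one (CNP0139207.0) | COc1c(-c2cc3c(OC)cc(O)cc3oc2=O)ccc2c1CCC(C)(C)O2 | target

**Count**

Total steps: 10 (steps 1–4 for the aryne precursor, steps 5–8 for the arylacetate, steps 9 and 10 after convergence). Longest linear sequence: 6 steps (1–4, 9, 10, or equally 5–8, 9, 10).

**Steps most likely to fail and fallbacks**

Step 9. The aryne or the quinone methide may be diverted before the enolate adds: direct C-arylation of the enolate by residual aryne, proton transfer that quenches the enolate, ester self-condensation, or hydrolysis of the aryne–DMF adduct. The fallback keeps the aryne insertion into DMF but finishes the annulation in a separate classical condensation. It sets out from 8 and 16: fluoride in DMF followed by an aqueous quench should hydrolyse quinone methide 20 to 2-hydroxy-6-methoxy-4-(methoxymethoxy)benzaldehyde F1, with C8a–O1 and C4a–C4 formed with the same regiochemistry. Ester 15 is saponified (LiOH, THF/H2O) to 2-(5-methoxy-2,2-dimethylchroman-6-yl)acetic acid F2. Perkin condensation of F1 with F2 (Ac2O, Et3N, 110 °C) then forms C3–C4 and O1–C2 and comes back to the route at coumarin 23.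

Step 1. Bromination may occur between the two hydroxyls or twice, because every free ring position is activated by three oxygens. The fallback uses steric shielding and sets out from 1: TIPSCl and imidazole in DMF should give 1-methoxy-3,5-bis(triisopropylsilyloxy)benzene F3. NBS in MeCN should then brominate a position flanked by the methoxy group and only one bulky silyloxy group, giving 2-bromo-1-methoxy-3,5-bis(triisopropylsilyloxy)benzene F4. Bu4NF in THF removes both silyl groups and the sequence comes back to the route at diol 2.

Step 8. Oxidation or nitration of the electron-rich ring C may compete with the aryl migration. The fallback is a sulfur-based rearrangement that sets out from ketone 14: the Willgerodt–Kindler reaction (S8, morpholine, 130 °C) should give 2-(5-methoxy-2,2-dimethylchroman-6-yl)-1-(morpholin-4-yl)ethane-1-thione F5. Hydrolysis (NaOH, aq. EtOH, reflux) gives 2-(5-methoxy-2,2-dimethylchroman-6-yl)acetic acid F2, and Fischer esterification (MeOH, cat. H2SO4, reflux) comes back to the route at ester 15.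

**Further compounds**

F1 | step 9 | 2-hydroxy-6-methoxy-4-(methoxymethoxy)benzaldehyde | COCOc1cc(O)c(C=O)c(OC)c1
F2 | step 9 | 2-(5-methoxy-2,2-dimethylchroman-6-yl)acetic acid | OC(=O)Cc1ccc2OC(C)(C)CCc2c1OC
F3 | step 1 | 1-methoxy-3,5-bis(triisopropylsilyloxy)benzene | COc1cc(O[Si](C(C)C)(C(C)C)C(C)C)cc(O[Si](C(C)C)(C(C)C)C(C)C)c1
F4 | step 1 | 2-bromo-1-methoxy-3,5-bis(triisopropylsilyloxy)benzene | COc1cc(O[Si](C(C)C)(C(C)C)C(C)C)cc(O[Si](C(C)C)(C(C)C)C(C)C)c1Br
F5 | step 8 | 2-(5-methoxy-2,2-dimethylchroman-6-yl)-1-(morpholin-4-yl)ethane-1-thione | S=C(Cc1ccc2OC(C)(C)CCc2c1OC)N1CCOCC1
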